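**Assumption:** the target has no stereocentre and no stereogenic double bond, so it is achiral and the structure as drawn is the single species to be made; 1,14-dibromotetradecane is taken as a catalogue chemical.

**Retrosynthetic overview**
1. Target 13 ⇒ cut the ring A C5–OMe bond last: oxidative C–H methoxylation of hydroxyquinone 11 with methanol, at the only ring carbon of the molecule that still carries hydrogen.
2. 11 ⇒ bis-arene 9: one global O-demethylation/oxidation brings ring B (from a tetramethoxyarene) and ring A (from a 1,3-dimethoxyarene, one C–H oxygenated) to the quinone level together.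
3. 9 ⇒ two aryl–CH2 bonds: lithiated 3,5-dimethoxytoluene and then lithiated tetramethoxytoluene 3 are alkylated in turn with 1,14-dibromotetradecane, so the two rings differ from the start.
4. 3 ⇒ 1,2,4,5-tetramethoxybenzene + MeI. No ring is built: both six-membered rings are bought as benzene rings; ring B and ring A become quinones in step 4, and ring A is completed in step 5.

**Step 1**
Reactants: 1 1,2,4,5-tetramethoxybenzene
Product: 3 1,2,4,5-tetramethoxy-3-methylbenzene, via tetramethoxyphenyllithium 2 (not isolated)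
Conditions: n-BuLi (1.05 equiv), THF, 0 °C, 1 h; then MeI (1.3 equiv), −78 °C to rt; recrystallise
Reagents that add atoms: iodomethane, CI
Why: Directed ortho-metalation removes a ring hydrogen flanked by two methoxy groups and the aryllithium is methylated by SN2 on MeI; no stereocentre is formed.

**Step 2**
Reactants: 4 3,5-dimethoxytoluene; 5 1,14-dibromotetradecane
Product: 7 2-(14-bromotetradecyl)-1,3-dimethoxy-5-methylbenzene, via dimethoxytolyllithium 6 (not isolated)
Conditions: 4, n-BuLi (1.05 equiv), THF, 0 °C to rt, 2 h; then cannulate into 5 (4 equiv), THF, 0 °C to rt; excess 5 recovered on silica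
Reagents that add atoms: none
Why: Directed ortho-metalation of a 1,3-dimethoxyarene goes to the carbon between the two methoxy groups (para to the methyl), and inverse addition to a fourfold excess of the primary dibromide makes SN2 mono-alkylation dominant; no stereocentre is formed.

**Step 3**
Reactants: 3 1,2,4,5-tetramethoxy-3-methylbenzene; 7 2-(14-bromotetradecyl)-1,3-dimethoxy-5-methylbenzene
Product: 9 3-[14-(2,6-dimethoxy-4-methylphenyl)tetradecyl]-1,2,4,5-tetramethoxy-6-methylbenzene, via tetramethoxytolyllithium 8 (not isolated)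
Conditions: 3 (1.3 equiv), n-BuLi (1.25 equiv), THF, 0 °C to rt, 1.5 h; then 7 (1.0 equiv), THF/DMPU 9:1, rt to 45 °C, 12 h
Reagents that add atoms: none
Why: The single ring hydrogen of 3 lies between two methoxy groups and is removed selectively (directed ortho-metalation), and SN2 alkylation of the aryllithium with primary bromide 7 joins the two different halves; no stereocentre is formed.

**Step 4**
Reactants: 9 3-[14-(2,6-dimethoxy-4-methylphenyl)tetradecyl]-1,2,4,5-tetramethoxy-6-methylbenzene
Product: 11 2,5-dihydroxy-3-[14-(2-hydroxy-4-methyl-3,6-dioxocyclohexa-1,4-dien-1-yl)tetradecyl]-6-methylcyclohexa-2,5-diene-1,4-dione, via hexol 10 (not isolated)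
Conditions: BBr3 (9 equiv), CH2Cl2, −78 °C to rt, 12 h; H2O, 0 °C, EtOAc extraction, solvent swap; crude 10, IBX (2.2 equiv), DMF, 0 °C to rt, 2 h; non-reductive work-up
Reagents that add atoms: 2-iodoxybenzoic acid (IBX), O=C1OI(=O)(O)c2ccccc12
Why: BBr3 cleaves all six aryl methyl ethers; the tetrol ring is dehydrogenated to the 2,5-dihydroxyquinone, and IBX ortho-oxygenates the 2,5-dialkylresorcinol ring at its only free (equivalent) positions via a pentavalent iodine aryloxy intermediate, giving a hydroxy-ortho-quinone that is the tautomer of the 2-hydroxy-para-quinone; no stereocentre is formed.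

**Step 5**
Reactants: 11 2,5-dihydroxy-3-[14-(2-hydroxy-4-methyl-3,6-dioxocyclohexa-1,4-dien-1-yl)tetradecyl]-6-methylcyclohexa-2,5-diene-1,4-dione
Product: 13 2,5-dihydroxy-3-[14-(2-hydroxy-5-methoxy-4-methyl-3,6-dioxocyclohexa-1,4-dien-1-yl)tetradecyl]-6-methylcyclohexa-2,5-diene-1,4-dione (the target), via methoxyhydroquinone 12 (not isolated)
Conditions: Cu(OTf)2 (3.3 equiv), 1,10-phenanthroline (3.3 equiv), 2,6-lutidine (3.5 equiv), dry MeOH/CH2Cl2 4:1, 3 Å sieves, O2 (1 atm), 40 °C, 12–24 h; evaporate, then EtOAc/aq. citric acid–Na2H2EDTA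
Reagents that add atoms: methanol, CO
Why: Proposed new method: divalent copper capped by phenanthroline binds the deprotonated hydroxy-carbonyl (O1/O2) chelate of ring A, giving a cationic copper dioxolene (the metal-bound 4-hydroxy-ortho-quinone tautomer) that is electrophilic at C5, the only ring carbon in the molecule still bearing hydrogen, so solvent methanol adds there in a conjugate (oxa-Michael) sense and the resulting copper-bound catechol 12 is dehydrogenated by divalent copper with O2 as terminal oxidant, which places the new C–OMe bond next to the ring methyl by construction and creates no stereocentre; ring B is held as an inert dicopper bis-chelate (hence 3.3 equiv of copper), never sees acid in methanol, and is released on work-up; the closest known reaction types are the ZnCl2-promoted oxidative addition of methanol to 1,4-benzoquinone, the aerobic oxidative amination of 2-hydroxy-3,6-dialkyl-1,4-benzoquinones at this same ring position, and copper/O2 dehydrogenative C–O coupling of ortho-quinones with phenols, none of which has been shown for an alcohol adding to a hydroxyquinone.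

**Compound list**
1 | 1,2,4,5-tetramethoxybenzene | COc1cc(OC)c(OC)cc1OC | starting material
2 | (2,3,5,6-tetramethoxyphenyl)lithium | [Li]c1c(OC)c(OC)cc(OC)c1OC | intermediate
3 | 1,2,4,5-tetramethoxy-3-methylbenzene | Cc1c(OC)c(OC)cc(OC)c1OC | intermediate
4 | 3,5-dimethoxytoluene (1,3-dimethoxy-5-methylbenzene) | COc1cc(C)cc(OC)c1 | starting material
5 | 1,14-dibromotetradecane | BrCCCCCCCCCCCCCCBr | starting material
6 | (2,6-dimethoxy-4-methylphenyl)lithium | [Li]c1c(OC)cc(C)cc1OC | intermediate
7 | 2-(14-bromotetradecyl)-1,3-dimethoxy-5-methylbenzene | COc1cc(C)cc(OC)c1CCCCCCCCCCCCCCBr | intermediate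
8 | (2,3,5,6-tetramethoxy-4-methylphenyl)lithium | [Li]c1c(OC)c(OC)c(C)c(OC)c1OC | intermediate
9 | 3-[14-(2,6-dimethoxy-4-methylphenyl)tetradecyl]-1,2,4,5-tetramethoxy-6-methylbenzene | COc1cc(C)cc(OC)c1CCCCCCCCCCCCCCc1c(OC)c(OC)c(C)c(OC)c1OC | intermediate
10 | 3-[14-(2,6-dihydroxy-4-methylphenyl)tetradecyl]-6-methylbenzene-1,2,4,5-tetrol | Cc1cc(O)c(CCCCCCCCCCCCCCc2c(O)c(O)c(C)c(O)c2O)c(O)c1 | intermediate
11 | 2,5-dihydroxy-3-[14-(2-hydroxy-4-methyl-3,6-dioxocyclohexa-1,4-dien-1-yl)tetradecyl]-6-methylcyclohexa-2,5-diene-1,4-dione | CC1=CC(=O)C(CCCCCCCCCCCCCCC2=C(O)C(=O)C(C)=C(O)C2=O)=C(O)C1=O | intermediate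
12 | 2,5-dihydroxy-3-methyl-6-[14-(2,3,6-trihydroxy-5-methoxy-4-methylphenyl)tetradecyl]cyclohexa-2,5-diene-1,4-dione | COc1c(C)c(O)c(O)c(CCCCCCCCCCCCCCC2=C(O)C(=O)C(C)=C(O)C2=O)c1O | intermediate
13 | 2,5-dihydroxy-3-[14-(2-hydroxy-5-methoxy-4-methyl-3,6-dioxocyclohexa-1,4-dien-1-yl)tetradecyl]-6-methylcyclohexa-2,5-diene-1,4-dione | COC1=C(C)C(=O)C(O)=C(CCCCCCCCCCCCCCC2=C(O)C(=O)C(C)=C(O)C2=O)C1=O | target

**Totals**
Total step count: 5. Longest linear sequence: 4 steps (step 1 or step 2, then steps 3, 4 and 5).

**Three steps most likely to fail**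

Step 5, the proposed methoxylation. Methanol is a weak nucleophile for an electron-rich hydroxyquinonate, ring B can sequester copper, and adventitious water would give the hydroxylated by-product. The fallback uses known chemistry, sets out from 11 and comes back at 13. Bromine (1.05 equiv) in AcOH/CHCl3 adds across the C5=C6 bond of the hydroxyquinone ring and HBr is lost, the classical halogenation of an alkylquinone C–H position, giving 2-[14-(5-bromo-2-hydroxy-4-methyl-3,6-dioxocyclohexa-1,4-dien-1-yl)tetradecyl]-3,6-dihydroxy-5-methylcyclohexa-2,5-diene-1,4-dione F1. Excess NaOMe in MeOH at reflux, followed by dilute HCl, then replaces the vinylic bromide by methoxide through addition–elimination and gives 13.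

Step 4, the global demethylation and double oxidation. The tetrol is air-sensitive, and IBX may attack the alkyl-bearing ortho carbon or over-oxidise. The fallback sets out from 9, comes back at 11, and avoids both BBr3 and phenol oxygenation. Vilsmeier–Haack formylation (POCl3, DMF) at the free position of the dimethoxy ring gives 2,4-dimethoxy-6-methyl-3-[14-(2,3,5,6-tetramethoxy-4-methylphenyl)tetradecyl]benzaldehyde F2. Dakin-type Baeyer–Villiger oxidation (mCPBA, CH2Cl2; then K2CO3, MeOH) turns the formyl group into a hydroxyl, giving 2,4-dimethoxy-6-methyl-3-[14-(2,3,5,6-tetramethoxy-4-methylphenyl)tetradecyl]phenol F3. Oxidative demethylation of both rings with (NH4)2Ce(NO3)6 in MeCN/H2O gives 2,5-dimethoxy-3-[14-(2-methoxy-4-methyl-3,6-dioxocyclohexa-1,4-dien-1-yl)tetradecyl]-6-methylcyclohexa-2,5-diene-1,4-dione F4. Hydrolysis of its three vinylogous methyl esters (2 M NaOH, EtOH/H2O, argon, 60 °C; then HCl) gives 11.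

Step 3, the alkylation of the hindered aryllithium 8 with one equivalent of bromide 7. Lithium–bromine exchange, elimination or low conversion could intervene. The fallback sets out from 3 and 7, comes back at 9, and replaces the SN2 step by a palladium-catalysed cross-coupling. Aryllithium 8, made from 3 as before, is quenched with I2 to give 3-iodo-1,2,4,5-tetramethoxy-6-methylbenzene F5. Zinc dust with LiCl in THF at 50 °C inserts into the C–Br bond of 7 to give [14-(2,6-dimethoxy-4-methylphenyl)tetradecyl]zinc bromide F6. Negishi coupling of F5 with F6 (Pd(OAc)2, SPhos, THF, 60 °C) gives 9.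

**Further compounds**
F1 | step 5 | 2-[14-(5-bromo-2-hydroxy-4-methyl-3,6-dioxocyclohexa-1,4-dien-1-yl)tetradecyl]-3,6-dihydroxy-5-methylcyclohexa-2,5-diene-1,4-dione | CC1=C(Br)C(=O)C(CCCCCCCCCCCCCCC2=C(O)C(=O)C(C)=C(O)C2=O)=C(O)C1=O
F2 | step 4 | 2,4-dimethoxy-6-methyl-3-[14-(2,3,5,6-tetramethoxy-4-methylphenyl)tetradecyl]benzaldehyde | COc1cc(C)c(C=O)c(OC)c1CCCCCCCCCCCCCCc1c(OC)c(OC)c(C)c(OC)c1OC
F3 | step 4 | 2,4-dimethoxy-6-methyl-3-[14-(2,3,5,6-tetramethoxy-4-methylphenyl)tetradecyl]phenol | COc1cc(C)c(O)c(OC)c1CCCCCCCCCCCCCCc1c(OC)c(OC)c(C)c(OC)c1OC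
F4 | step 4 | 2,5-dimethoxy-3-[14-(2-methoxy-4-methyl-3,6-dioxocyclohexa-1,4-dien-1-yl)tetradecyl]-6-methylcyclohexa-2,5-diene-1,4-dione | COC1=C(CCCCCCCCCCCCCCC2=C(OC)C(=O)C(C)=C(OC)C2=O)C(=O)C=C(C)C1=O
F5 | step 3 | 3-iodo-1,2,4,5-tetramethoxy-6-methylbenzene | Cc1c(OC)c(OC)c(I)c(OC)c1OC
F6 | step 3 | [14-(2,6-dimethoxy-4-methylphenyl)tetradecyl]zinc bromide | COc1cc(C)cc(OC)c1CCCCCCCCCCCCCC[Zn]Br
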